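**Retrosynthetic overview**
1. S–O bond: the hydrogen sulfate goes on last, onto the ring A phenol freed from a methyl ether.
2. Ring A is built de novo. Its 3,5-Br2 pattern comes from a 4-NH2 group (ortho,ortho-dibromination, then deamination). That amine comes from a 4-nitrophenol, made by double aldol condensation of nitromalonaldehyde with the acetonyl ether of the ring B phenol; the first ring C–C bond is intermolecular.
3. Ring B is built the same way. Its 3,4,5-Br3 pattern comes from a 4-NH2 group (dibromination, then Sandmeyer), which comes from the 4-nitrophenol made from nitromalonaldehyde and the acetonyl ether of 4-bromo-2-iodophenol.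
4. Both diaryl ether C–O bonds therefore begin as plain phenol O-alkylations with chloroacetone, so no aryl–O coupling is run next to C–I or C–Br bonds.
5. Ring order: ring C (from 4-bromophenol), then ring B (first benzannulation), then ring A (second benzannulation).

Assumption: the SMILES holds no stereocentre and the diaryl ether axes rotate freely at room temperature, so the target is achiral and no enantiomer has to be selected; the free hydrogen sulfate is taken as the final form.

**Route**

Step 1
Reactants: 1 mucobromic acid ((Z)-2,3-dibromo-4-oxobut-2-enoic acid)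
Product: 2 sodium nitromalonaldehyde monohydrate (Na[C3H2NO4]·H2O)
Conditions: NaNO2 (3.7 equiv), H2O–EtOH, 54 °C, 1.5 h; 0 °C, filter; recrystallise from aq EtOH (impact- and heat-sensitive solid: work behind a shield, never dry hot)
Reagents that add atoms: NaNO2, [Na+].[O-]N=O; water, O
Why: Nucleophilic vinylic substitution (addition–elimination) of both vinylic bromides by nitrite and water, followed by decarboxylation, gives the strongly stabilised nitromalonaldehyde anion, which crystallises from the cold mixture as its sodium salt.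

Step 2
Reactants: 3 4-bromophenol
Product: 4 4-bromo-2-iodophenol
Conditions: NIS (1.0 equiv), p-TsOH·H2O (10 mol %), MeCN, rt, 12 h
Reagents that add atoms: N-iodosuccinimide, O=C1CCC(=O)N1I
Why: In this electrophilic aromatic iodination the para position is blocked by Br, so the OH group sends the single equivalent of electrophilic iodine to one ortho carbon.

Step 3
Reactants: 4 4-bromo-2-iodophenol; 5 chloroacetone
Product: 6 1-(4-bromo-2-iodophenoxy)propan-2-one
Conditions: K2CO3 (1.5 equiv), acetone, reflux, 6 h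
Reagents that add atoms: none
Why: In this Williamson ether synthesis the phenoxide displaces chloride from the highly SN2-active α-chloroketone, and the aryl halides are inert under these conditions.

Step 4
Reactants: 6 1-(4-bromo-2-iodophenoxy)propan-2-one; 2 sodium nitromalonaldehyde monohydrate (1.2 equiv)
Product: 8 2-(4-bromo-2-iodophenoxy)-4-nitrophenol, via open-chain aldol condensation product 7 (not isolated)
Conditions: NaOH (1.5 equiv, 1 M aq), EtOH–THF, 0 °C → rt, 48–72 h; then 2 M HCl to pH 2
Reagents that add atoms: none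
Why: An intermolecular aldol condensation of the enolate of 6 with one formyl group of 2 makes the first ring C–C bond, the other α-carbon closes ring B by intramolecular aldol condensation, and loss of water aromatises irreversibly to the 4-nitrophenolate (nitromalonaldehyde–ketone benzannulation, Hill nitrophenol synthesis); because both α-carbons of 6 end up in the ring, only one regioisomer can form.

Step 5
Reactants: 8 2-(4-bromo-2-iodophenoxy)-4-nitrophenol
Product: 9 2-(4-bromo-2-iodophenoxy)-1-methoxy-4-nitrobenzene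
Conditions: MeI (1.5 equiv), K2CO3 (2 equiv), DMF, rt, 6 h
Reagents that add atoms: iodomethane, CI
Why: Williamson O-methylation of the acidic nitrophenol caps the oxygen, so the later aminophenol stage cannot be oxidised to a quinone imine.

Step 6
Reactants: 9 2-(4-bromo-2-iodophenoxy)-1-methoxy-4-nitrobenzene
Product: 10 3-(4-bromo-2-iodophenoxy)-4-methoxyaniline
Conditions: Fe powder (6 equiv), AcOH–EtOH–H2O (1:2:1), 60 °C, 2 h; filter through Celite
Reagents that add atoms: none
Why: A Béchamp-type iron reduction converts ArNO2 to ArNH2 by electron transfer and leaves C–Br, C–I and ether bonds untouched, unlike catalytic hydrogenation.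

Step 7
Reactants: 10 3-(4-bromo-2-iodophenoxy)-4-methoxyaniline
Product: 11 2,6-dibromo-3-(4-bromo-2-iodophenoxy)-4-methoxyaniline
Conditions: NBS (2.1 equiv), MeCN, 0 °C → rt, dark, 3 h
Reagents that add atoms: N-bromosuccinimide, O=C1CCC(=O)N1Br
Why: In this electrophilic aromatic bromination the two open carbons ortho to NH2 are also ortho and para to the aryloxy oxygen and the para carbon is blocked, so both bromines enter there while the halogenated ring C is far too deactivated to compete.

Step 8
Reactants: 11 2,6-dibromo-3-(4-bromo-2-iodophenoxy)-4-methoxyaniline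
Product: 13 1,2,3-tribromo-4-(4-bromo-2-iodophenoxy)-5-methoxybenzene, via arenediazonium bromide 12 (not isolated)
Conditions: t-BuONO (1.5 equiv), CuBr2 (1.2 equiv), MeCN, 0 °C → 60 °C, 2 h
Reagents that add atoms: CuBr2, [Cu+2].[Br-].[Br-]
Why: In this non-aqueous Sandmeyer bromination the alkyl nitrite diazotises even this weakly basic 2,6-dibromoaniline in homogeneous solution, copper-mediated electron transfer expels N2, the aryl radical (remote from ring C) takes Br from CuBr2, and the acid-free medium spares the C–I bond.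

Step 9
Reactants: 13 1,2,3-tribromo-4-(4-bromo-2-iodophenoxy)-5-methoxybenzene
Product: 15 3,4,5-tribromo-2-(4-bromo-2-iodophenoxy)phenol, via aryloxydibromoborane 14 (not isolated)
Conditions: BBr3 (3 equiv), CH2Cl2, −78 °C → rt, 12 h; then ice–water
Reagents that add atoms: none
Why: In this Lewis-acid ether cleavage BBr3 binds the methoxy oxygen and bromide attacks the methyl carbon by SN2, a path closed to the diaryl ether, which therefore survives.

Step 10
Reactants: 15 3,4,5-tribromo-2-(4-bromo-2-iodophenoxy)phenol; 5 chloroacetone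
Product: 16 1-[3,4,5-tribromo-2-(4-bromo-2-iodophenoxy)phenoxy]propan-2-one
Conditions: K2CO3 (1.5 equiv), acetone, reflux, 8 h
Reagents that add atoms: none
Why: Williamson ether synthesis works here because the acidic polybromophenol is fully ionised by K2CO3 and its oxygen has only one ortho substituent, so SN2 on chloroacetone stays easy.

Step 11
Reactants: 16 1-[3,4,5-tribromo-2-(4-bromo-2-iodophenoxy)phenoxy]propan-2-one; 2 sodium nitromalonaldehyde monohydrate (1.5 equiv)
Product: 18 4-nitro-2-[3,4,5-tribromo-2-(4-bromo-2-iodophenoxy)phenoxy]phenol, via open-chain aldol condensation product 17 (not isolated)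
Conditions: NaOH (2 equiv, 1 M aq), THF–EtOH, 0 °C → rt, 72–96 h; then 2 M HCl to pH 2
Reagents that add atoms: none
Why: The same sequence of intermolecular aldol condensation, intramolecular aldol condensation and aromatisation builds ring A around the acetonyl carbons, placing OH, OAr and NO2 at C1, C2 and C4 with no regiochemical choice, and the free phenolate para to NO2 is the most stabilised one, so no Smiles rearrangement is driven.

Step 12
Reactants: 18 4-nitro-2-[3,4,5-tribromo-2-(4-bromo-2-iodophenoxy)phenoxy]phenol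
Product: 19 1,2,3-tribromo-4-(4-bromo-2-iodophenoxy)-5-(2-methoxy-5-nitrophenoxy)benzene
Conditions: MeI (1.5 equiv), K2CO3 (2 equiv), DMF, rt, 6 h
Reagents that add atoms: iodomethane, CI
Why: Williamson O-methylation of the only acidic OH protects the future sulfation site through the amine chemistry.

Step 13
Reactants: 19 1,2,3-tribromo-4-(4-bromo-2-iodophenoxy)-5-(2-methoxy-5-nitrophenoxy)benzene
Product: 20 4-methoxy-3-[3,4,5-tribromo-2-(4-bromo-2-iodophenoxy)phenoxy]aniline
Conditions: Fe powder (6 equiv), AcOH–EtOH–THF–H2O, 60 °C, 3 h; filter through Celite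
Reagents that add atoms: none
Why: The Béchamp-type iron reduction is chemoselective for the nitro group and does not hydrodehalogenate the five aryl halide positions.

Step 14
Reactants: 20 4-methoxy-3-[3,4,5-tribromo-2-(4-bromo-2-iodophenoxy)phenoxy]aniline
Product: 21 2,6-dibromo-4-methoxy-3-[3,4,5-tribromo-2-(4-bromo-2-iodophenoxy)phenoxy]aniline
Conditions: NBS (2.1 equiv), MeCN–THF, 0 °C → rt, dark, 3 h
Reagents that add atoms: N-bromosuccinimide, O=C1CCC(=O)N1Br
Why: This electrophilic aromatic bromination goes only to the aniline ring, at the two carbons ortho to NH2 that are reinforced by the aryloxy oxygen, and these are exactly C3 and C5 of ring A.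

Step 15
Reactants: 21 2,6-dibromo-4-methoxy-3-[3,4,5-tribromo-2-(4-bromo-2-iodophenoxy)phenoxy]aniline
Product: 23 1,5-dibromo-3-methoxy-2-[3,4,5-tribromo-2-(4-bromo-2-iodophenoxy)phenoxy]benzene, via arenediazonium hydrogen sulfate 22 (not isolated)
Conditions: conc. H2SO4 (10 equiv), NaNO2 (3 equiv, in portions), EtOH–toluene (3:1), 70–75 °C, 2 h
Reagents that add atoms: none
Why: In this hydrodediazoniation (reductive deamination) the electron-poor 2,6-dibromoarenediazonium ion is reduced by hot ethanol in a radical chain, as in the classical conversion of 2,4,6-tribromoaniline into 1,3,5-tribromobenzene, so the amino group that steered the bromines is erased.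

Step 16
Reactants: 23 1,5-dibromo-3-methoxy-2-[3,4,5-tribromo-2-(4-bromo-2-iodophenoxy)phenoxy]benzene
Product: 25 3,5-dibromo-2-[3,4,5-tribromo-2-(4-bromo-2-iodophenoxy)phenoxy]phenol (bromoiesol B), via aryloxydibromoborane 24 (not isolated)
Conditions: BBr3 (3 equiv), CH2Cl2, −78 °C → rt, 12 h; then ice–water
Reagents that add atoms: none
Why: In this Lewis-acid ether cleavage only the methyl–oxygen bond can be opened by SN2 attack of bromide, so both diaryl ethers and all aryl halides remain.

Step 17
Reactants: 25 3,5-dibromo-2-[3,4,5-tribromo-2-(4-bromo-2-iodophenoxy)phenoxy]phenol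
Product: 27 sodium 3,5-dibromo-2-[3,4,5-tribromo-2-(4-bromo-2-iodophenoxy)phenoxy]phenyl sulfate, via pyridinium aryl sulfate 26 (not isolated)
Conditions: SO3·pyridine (5 equiv), pyridine, 40 °C, 12 h; then NaHCO3 (aq), 0 °C; C18 reversed-phase column (H2O → MeOH)
Reagents that add atoms: sulfur trioxide–pyridine complex, O=S(=O)([O-])[n+]1ccccc1; NaHCO3, [Na+].OC(=O)[O-]
Why: In this O-sulfation the phenol oxygen attacks the sulfur of the mild, buffered SO3 donor, the deactivated rings are not C-sulfonated, and exchange to the sodium salt gives a stable form that can be freed from inorganic sulfate.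

Step 18
Reactants: 27 sodium 3,5-dibromo-2-[3,4,5-tribromo-2-(4-bromo-2-iodophenoxy)phenoxy]phenyl sulfate
Product: 28 3,5-dibromo-2-[3,4,5-tribromo-2-(4-bromo-2-iodophenoxy)phenoxy]phenyl hydrogen sulfate (bromoiesol B sulfate)
Conditions: HCl (1.0 equiv, 4 M in 1,4-dioxane), dry MeCN, 0 °C, 10 min; filter off NaCl; evaporate below 20 °C; store at −20 °C
Reagents that add atoms: none
Why: This protonation by salt metathesis is driven by precipitation of NaCl from MeCN, and the cold, water-free medium suppresses acid-catalysed hydrolysis of the aryl hydrogen sulfate.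

**Compound list**
1 | mucobromic acid, (Z)-2,3-dibromo-4-oxobut-2-enoic acid | O=C/C(Br)=C(Br)\C(=O)O | starting material
2 | sodium nitromalonaldehyde monohydrate (Na[C3H2NO4]·H2O) | O=CC(=C[O-])[N+](=O)[O-].[Na+].O | intermediate
3 | 4-bromophenol | Oc1ccc(Br)cc1 | starting material
4 | 4-bromo-2-iodophenol | Oc1ccc(Br)cc1I | intermediate
5 | chloroacetone | CC(=O)CCl | starting material
6 | 1-(4-bromo-2-iodophenoxy)propan-2-one | CC(=O)COc1ccc(Br)cc1I | intermediate
7 | 4-(4-bromo-2-iodophenoxy)-2-nitro-5-oxohex-3-enal (in the flask a delocalised sodium salt; C=C geometry and C2 labile, no descriptor; drawn for first attack through the aryloxymethylene carbon) | CC(=O)C(Oc1ccc(Br)cc1I)=CC(C=O)[N+](=O)[O-] | intermediate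
8 | 2-(4-bromo-2-iodophenoxy)-4-nitrophenol | Oc1ccc([N+](=O)[O-])cc1Oc1ccc(Br)cc1I | intermediate
9 | 2-(4-bromo-2-iodophenoxy)-1-methoxy-4-nitrobenzene | COc1ccc([N+](=O)[O-])cc1Oc1ccc(Br)cc1I | intermediate
10 | 3-(4-bromo-2-iodophenoxy)-4-methoxyaniline | COc1ccc(N)cc1Oc1ccc(Br)cc1I | intermediate
11 | 2,6-dibromo-3-(4-bromo-2-iodophenoxy)-4-methoxyaniline | COc1cc(Br)c(N)c(Br)c1Oc1ccc(Br)cc1I | intermediate
12 | 2,6-dibromo-3-(4-bromo-2-iodophenoxy)-4-methoxybenzenediazonium bromide | COc1cc(Br)c([N+]#N)c(Br)c1Oc1ccc(Br)cc1I.[Br-] | intermediate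
13 | 1,2,3-tribromo-4-(4-bromo-2-iodophenoxy)-5-methoxybenzene | COc1cc(Br)c(Br)c(Br)c1Oc1ccc(Br)cc1I | intermediate
14 | dibromo[3,4,5-tribromo-2-(4-bromo-2-iodophenoxy)phenoxy]borane | BrB(Br)Oc1cc(Br)c(Br)c(Br)c1Oc1ccc(Br)cc1I | intermediate
15 | 3,4,5-tribromo-2-(4-bromo-2-iodophenoxy)phenol | Oc1cc(Br)c(Br)c(Br)c1Oc1ccc(Br)cc1I | intermediate
16 | 1-[3,4,5-tribromo-2-(4-bromo-2-iodophenoxy)phenoxy]propan-2-one | CC(=O)COc1cc(Br)c(Br)c(Br)c1Oc1ccc(Br)cc1I | intermediate
17 | 2-nitro-5-oxo-4-[3,4,5-tribromo-2-(4-bromo-2-iodophenoxy)phenoxy]hex-3-enal (delocalised sodium salt in the flask; no fixed descriptor) | CC(=O)C(Oc1cc(Br)c(Br)c(Br)c1Oc1ccc(Br)cc1I)=CC(C=O)[N+](=O)[O-] | intermediate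
18 | 4-nitro-2-[3,4,5-tribromo-2-(4-bromo-2-iodophenoxy)phenoxy]phenol | Oc1ccc([N+](=O)[O-])cc1Oc1cc(Br)c(Br)c(Br)c1Oc1ccc(Br)cc1I | intermediate
19 | 1,2,3-tribromo-4-(4-bromo-2-iodophenoxy)-5-(2-methoxy-5-nitrophenoxy)benzene | COc1ccc([N+](=O)[O-])cc1Oc1cc(Br)c(Br)c(Br)c1Oc1ccc(Br)cc1I | intermediate
20 | 4-methoxy-3-[3,4,5-tribromo-2-(4-bromo-2-iodophenoxy)phenoxy]aniline | COc1ccc(N)cc1Oc1cc(Br)c(Br)c(Br)c1Oc1ccc(Br)cc1I | intermediate
21 | 2,6-dibromo-4-methoxy-3-[3,4,5-tribromo-2-(4-bromo-2-iodophenoxy)phenoxy]aniline | COc1cc(Br)c(N)c(Br)c1Oc1cc(Br)c(Br)c(Br)c1Oc1ccc(Br)cc1I | intermediate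
22 | 2,6-dibromo-4-methoxy-3-[3,4,5-tribromo-2-(4-bromo-2-iodophenoxy)phenoxy]benzenediazonium hydrogen sulfate | COc1cc(Br)c([N+]#N)c(Br)c1Oc1cc(Br)c(Br)c(Br)c1Oc1ccc(Br)cc1I.OS(=O)(=O)[O-] | intermediate
23 | 1,5-dibromo-3-methoxy-2-[3,4,5-tribromo-2-(4-bromo-2-iodophenoxy)phenoxy]benzene | COc1cc(Br)cc(Br)c1Oc1cc(Br)c(Br)c(Br)c1Oc1ccc(Br)cc1I | intermediate
24 | dibromo{3,5-dibromo-2-[3,4,5-tribromo-2-(4-bromo-2-iodophenoxy)phenoxy]phenoxy}borane | BrB(Br)Oc1cc(Br)cc(Br)c1Oc1cc(Br)c(Br)c(Br)c1Oc1ccc(Br)cc1I | intermediate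
25 | 3,5-dibromo-2-[3,4,5-tribromo-2-(4-bromo-2-iodophenoxy)phenoxy]phenol (bromoiesol B) | Oc1cc(Br)cc(Br)c1Oc1cc(Br)c(Br)c(Br)c1Oc1ccc(Br)cc1I | intermediate
26 | pyridinium 3,5-dibromo-2-[3,4,5-tribromo-2-(4-bromo-2-iodophenoxy)phenoxy]phenyl sulfate | c1cc[nH+]cc1.[O-]S(=O)(=O)Oc1cc(Br)cc(Br)c1Oc1cc(Br)c(Br)c(Br)c1Oc1ccc(Br)cc1I | intermediate
27 | sodium 3,5-dibromo-2-[3,4,5-tribromo-2-(4-bromo-2-iodophenoxy)phenoxy]phenyl sulfate | [Na+].[O-]S(=O)(=O)Oc1cc(Br)cc(Br)c1Oc1cc(Br)c(Br)c(Br)c1Oc1ccc(Br)cc1I | intermediate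
28 | bromoiesol B sulfate, 3,5-dibromo-2-[3,4,5-tribromo-2-(4-bromo-2-iodophenoxy)phenoxy]phenyl hydrogen sulfate (achiral) | O=S(=O)(O)Oc1cc(Br)cc(Br)c1Oc1cc(Br)c(Br)c(Br)c1Oc1ccc(Br)cc1I | target

**Totals**
Total step count: 18.
Longest linear sequence: 17 steps (3 → 28, steps 2 to 18). Step 1 is a side branch whose product 2 is used twice.

**Three steps most likely to fail**

Step 11 (second benzannulation). Ketone 16 is large and poorly soluble in aqueous-alcoholic base, the nitromalonaldehyde anion is a sluggish electrophile, and self-aldol of 16 can compete. The fallback brings ring A in ready-made instead of building it. It sets out from 15 and comes back at 25, bypassing steps 10 to 16.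
- An SNAr reaction of 15 with commercial 3,5-dibromo-2-fluorobenzaldehyde (K2CO3, DMF, 90 °C; the ortho formyl group activates the fluoride) gives 3,5-dibromo-2-[3,4,5-tribromo-2-(4-bromo-2-iodophenoxy)phenoxy]benzaldehyde F1.
- Baeyer–Villiger oxidation (mCPBA, CH2Cl2, reflux) follows; a Na2S2O3 wash returns any aryl iodide that the peracid raised to a trivalent iodine species. This gives 3,5-dibromo-2-[3,4,5-tribromo-2-(4-bromo-2-iodophenoxy)phenoxy]phenyl formate F2.
- Methanolysis (catalytic K2CO3, MeOH, rt) releases phenol 25.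

Step 4 (first benzannulation). The reaction is slow, yields with unsymmetrical ketones are moderate, and 2 is a hazardous reagent. The fallback makes the ring B–O–ring C bond by metal-free O-arylation with a diaryliodonium salt. It sets out from 4 and comes back at 9.
- Commercial 2-iodo-1-methoxy-4-nitrobenzene is oxidised with mCPBA and p-TsOH·H2O in MeCN at 75 °C to 2-[hydroxy(tosyloxy)iodo]-1-methoxy-4-nitrobenzene F3.
- F3 is trapped in the same flask by 1,3,5-trimethoxybenzene to give (2-methoxy-5-nitrophenyl)(2,4,6-trimethoxyphenyl)iodonium tosylate F4.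
- Phenol 4 with K2CO3 in MeCN at 55 °C then takes over the electron-poor aryl group of F4 by ligand coupling. The electron-rich trimethoxyphenyl group stays on iodine, and no metal is present that could touch C–I or C–Br. The product is 9.

Step 17 (sulfation). The phenol is electron-poor and flanked by a bulky aryloxy group, so conversion may stall and the salt can hydrolyse on purification. The fallback carries the sulfate as a neutral diester that can be chromatographed. It sets out from 25 and comes back at 27.
- Phenol 25 is deprotonated with NaH in THF at 0 °C and treated with commercial neopentyl chlorosulfate. This gives 2,2-dimethylpropyl 3,5-dibromo-2-[3,4,5-tribromo-2-(4-bromo-2-iodophenoxy)phenoxy]phenyl sulfate F5, which is purified on silica.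
- NaN3 in DMF at 65 °C removes the neopentyl group by SN2 at carbon and delivers sodium salt 27 directly.

**Further compounds**
F1 | step 11 | 3,5-dibromo-2-[3,4,5-tribromo-2-(4-bromo-2-iodophenoxy)phenoxy]benzaldehyde | O=Cc1cc(Br)cc(Br)c1Oc1cc(Br)c(Br)c(Br)c1Oc1ccc(Br)cc1I
F2 | step 11 | 3,5-dibromo-2-[3,4,5-tribromo-2-(4-bromo-2-iodophenoxy)phenoxy]phenyl formate | O=COc1cc(Br)cc(Br)c1Oc1cc(Br)c(Br)c(Br)c1Oc1ccc(Br)cc1I
F3 | step 4 | 2-[hydroxy(tosyloxy)iodo]-1-methoxy-4-nitrobenzene | COc1ccc([N+](=O)[O-])cc1I(O)OS(=O)(=O)c1ccc(C)cc1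
F4 | step 4 | (2-methoxy-5-nitrophenyl)(2,4,6-trimethoxyphenyl)iodonium tosylate | COc1ccc([N+](=O)[O-])cc1[I+]c1c(OC)cc(OC)cc1OC.Cc1ccc(S(=O)(=O)[O-])cc1
F5 | step 17 | 2,2-dimethylpropyl 3,5-dibromo-2-[3,4,5-tribromo-2-(4-bromo-2-iodophenoxy)phenoxy]phenyl sulfate | CC(C)(C)COS(=O)(=O)Oc1cc(Br)cc(Br)c1Oc1cc(Br)c(Br)c(Br)c1Oc1ccc(Br)cc1I
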